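## Retrosynthetic overview

- The target is reached from cyclohexenol 20 by acetylation of O2, removal of the 4-methoxybenzyl group, Mitsunobu benzoylation with inversion at C3, and desilylation of O1.
- 20 comes from a one-pot [3+3] annulation of aldehyde–acetal 7 (C2–C1(–C7)–C6) with the bifunctional allylboronate 16 (C3–C4–C5): allylboration makes C2–C3, then a vinylsilane/oxocarbenium closure makes C5–C6. The cyclohexene is the only ring built in the route and it forms here.
- Enabling feature: the two oxygenated ring carbons C2 and C6 both sit on the quaternary carbinol C1, so they are the two ends of one masked hydroxymalonaldehyde. The C6 methyl ether is allylic to C4=C5 (methyl oxocarbenium plus vinylsilane) and the C2/C3 diol is homoallylic/allylic to the same alkene (alkoxyallylation), so one three-carbon reagent can bridge C2 and C6.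
- 7 comes from methacrolein (acetal, allylic oxidation, asymmetric epoxidation setting C1, benzoate opening, silylation, oxidation). 16 comes from 4-methoxybenzyl alcohol and trichloroethylene (ynol ether), hydroboration, and Matteson homologation with (chloromethyl)trimethylsilane.

Key step: step 10

Remark: locants follow the target throughout (C1 quaternary carbinol carbon, C2 acetoxy carbon, C3 benzoyloxy carbon, C4=C5 alkene, C6 methoxy carbon, C7 exocyclic CH2), also in the cyclohexene names; the key step assumes that the enantiopure aldehyde selects the matched enantiomer of racemic 16.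

## Route

Step 1
Reactants: 1 methacrolein (2-methylprop-2-enal)
Product: 2 3,3-dimethoxy-2-methylprop-1-ene
Conditions: HC(OMe)3, NH4NO3 (cat.), MeOH, rt
Reagents that add atoms: trimethyl orthoformate, COC(OC)OC
Why: Acetalisation with an orthoester as water scavenger; the weakly acidic ammonium salt should avoid conjugate addition of methanol to the enal.

Step 2
Reactants: 2 3,3-dimethoxy-2-methylprop-1-ene
Product: 3 2-(dimethoxymethyl)prop-2-en-1-ol
Conditions: SeO2 (0.3 equiv), t-BuOOH, CH2Cl2, 0 °C to rt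
Reagents that add atoms: selenium dioxide, O=[Se]=O (oxygen carrier, substoichiometric); tert-butyl hydroperoxide, CC(C)(C)OO (terminal oxidant)
Why: Riley-type allylic oxidation (ene reaction, then [2,3]-sigmatropic shift) should hydroxylate the methyl group of the 1,1-disubstituted alkene, the electron-poor acetal C–H being slower.

Step 3
Reactants: 3 2-(dimethoxymethyl)prop-2-en-1-ol
Product: 4 (R)-[2-(dimethoxymethyl)oxiran-2-yl]methanol
Conditions: Ti(OiPr)4 (10 mol%), D-(−)-diethyl tartrate (12 mol%), t-BuOOH, 4 Å MS, CH2Cl2, −20 °C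
Reagents that add atoms: tert-butyl hydroperoxide, CC(C)(C)OO
Why: Sharpless asymmetric epoxidation of a 2-substituted allylic alcohol; the D-tartrate ligand should deliver oxygen to the face that gives the R epoxide, which fixes C1.

Step 4
Reactants: 4 (R)-[2-(dimethoxymethyl)oxiran-2-yl]methanol
Product: 5 (R)-2-(dimethoxymethyl)-2,3-dihydroxypropyl benzoate
Conditions: PhCO2H, Ti(OiPr)4, CH2Cl2, 0 °C to rt
Reagents that add atoms: benzoic acid, OC(=O)c1ccccc1
Why: Ti(OiPr)4-assisted opening of a 2,3-epoxy alcohol by a carboxylate at the distal, unsubstituted epoxide carbon leaves the C1–O bond untouched and installs the C7 benzoate of the target.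

Step 5
Reactants: 5 (R)-2-(dimethoxymethyl)-2,3-dihydroxypropyl benzoate
Product: 6 (S)-2-(dimethoxymethyl)-2,3-bis[(triethylsilyl)oxy]propyl benzoate
Conditions: TESOTf, 2,6-lutidine, CH2Cl2, −78 to 0 °C
Reagents that add atoms: triethylsilyl trifluoromethanesulfonate, CC[Si](CC)(CC)OS(=O)(=O)C(F)(F)F
Why: A silyl triflate with a hindered base silylates the primary and the tertiary hydroxyl quickly at low temperature, which also stops any benzoyl shift between the two primary oxygens.

Step 6
Reactants: 6 (S)-2-(dimethoxymethyl)-2,3-bis[(triethylsilyl)oxy]propyl benzoate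
Product: 7 (S)-2-(dimethoxymethyl)-3-oxo-2-[(triethylsilyl)oxy]propyl benzoate
Conditions: (COCl)2, DMSO, CH2Cl2, −78 to −35 °C; Et3N, −78 to 0 °C
Reagents that add atoms: none
Why: Under Swern conditions a primary triethylsilyl ether is cleaved and oxidised directly to the aldehyde while the hindered tertiary silyl ether stays, and the aldehyde has no α-hydrogen so C1 cannot epimerise.

Step 7
Reactants: 8 4-methoxybenzyl alcohol; 9 trichloroethylene
Product: 12 1-[(ethynyloxy)methyl]-4-methoxybenzene, via dichlorovinyl ether 10 (not isolated), via lithium alkynyl ether 11 (not isolated)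
Conditions: KH, THF, 0 °C; Cl2C=CHCl, −50 °C to rt; n-BuLi (2.5 equiv), −78 to −40 °C; MeOH, −78 °C
Reagents that add atoms: none
Why: Alkoxide substitution on trichloroethylene gives 10, which n-BuLi converts by dehydrochlorination and chlorine–lithium exchange into 11 that is protonated (standard ynol ether synthesis); the product is kept at or below room temperature because benzyl ynol ethers rearrange on heating.

Step 8
Reactants: 12 1-[(ethynyloxy)methyl]-4-methoxybenzene
Product: 13 (E)-2-{2-[(4-methoxybenzyl)oxy]ethenyl}-4,4,5,5-tetramethyl-1,3,2-dioxaborolane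
Conditions: HBpin, Cp2Zr(H)Cl (5 mol%), Et3N (cat.), CH2Cl2, rt
Reagents that add atoms: pinacolborane, CC1(C)OBOC1(C)C
Why: Zirconium-catalysed syn hydroboration of an alkoxyalkyne places boron on the terminal carbon and should give only the E β-alkoxyvinylboronate.

Step 9
Reactants: 13 (E)-2-{2-[(4-methoxybenzyl)oxy]ethenyl}-4,4,5,5-tetramethyl-1,3,2-dioxaborolane; 14 (chloromethyl)trimethylsilane
Product: 16 rac-(E)-2-{3-[(4-methoxybenzyl)oxy]-1-(trimethylsilyl)prop-2-en-1-yl}-4,4,5,5-tetramethyl-1,3,2-dioxaborolane, via boronate complex 15 (not isolated)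
Conditions: 14, s-BuLi, TMEDA, THF, −78 °C; then 13, −78 °C to rt
Reagents that add atoms: none
Why: Matteson homologation: the lithiated chlorosilane adds to boron and the alkenyl group of 15 then migrates with loss of chloride, which inserts the silyl-bearing carbon C5 between boron and the enol ether with retention of the E geometry.

Step 10
Reactants: 7 (S)-2-(dimethoxymethyl)-3-oxo-2-[(triethylsilyl)oxy]propyl benzoate; 16 rac-(E)-2-{3-[(4-methoxybenzyl)oxy]-1-(trimethylsilyl)prop-2-en-1-yl}-4,4,5,5-tetramethyl-1,3,2-dioxaborolane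
Product: 20 [(1S,2S,3S,6S)-2-hydroxy-6-methoxy-3-[(4-methoxybenzyl)oxy]-1-[(triethylsilyl)oxy]cyclohex-4-en-1-yl]methyl benzoate, via allylboration adduct 17 (not isolated), via oxocarbenium triflate 18 (not isolated), via cyclohexenyl borate 19 (not isolated)
Conditions: rac-16 (2.5 equiv), PhMe, 45 °C; i-PrCHO, 45 °C, then evaporation; CH2Cl2, 2,6-di-tert-butyl-4-methylpyridine, TMSOTf (0.3 equiv), −78 to −30 °C; aq. NaHCO3
Reagents that add atoms: none
Why: The pinacol allylboronate adds to the aldehyde without Lewis acid through a chair transition state (closest known type: aldehyde additions of α-silyl and of (E)-γ-alkoxy allylboronates), which forms C2–C3 as borate 17 and leaves the acetal untouched; TMSOTf then ionises the dimethyl acetal to 18, whose C6 is attacked by the silyl-bearing carbon C5 with loss of the silyl group (closest known type: vinylsilane-terminated acetal cyclisation), which forms C5–C6 and gives 19. The cyclohexene closes in this second event as a six-membered cation–olefin cyclisation in the endocyclic mode, possible only because the vinylsilane is cis. C2 is controlled by C1 (Felkin–Anh attack anti to the C1–OSiEt3 bond, past the small CH2OBz arm, which puts the C2 and C1 oxygens cis on the future ring), C3 by the E enol ether in the chair (2,3-anti, so the C3 oxygen is cis to the C2 oxygen), and the Z alkene by the pseudo-axial α-silyl group. C6 is controlled in the ring closure, where a chair-like array with a pseudo-equatorial oxocarbenium avoids a 1,3-diaxial contact with the axial C2 oxygen and should place the methoxy group trans to the C1 oxygen. The step needs the aldehyde to react before the acetal, which the order of addition secures, and it needs matched double stereodifferentiation, for which racemic 16 is used in excess so that its matched enantiomer is consumed first; the surplus enol ether is quenched with isobutyraldehyde before the Lewis acid is added so that it cannot trap 18.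

Step 11
Reactants: 20 [(1S,2S,3S,6S)-2-hydroxy-6-methoxy-3-[(4-methoxybenzyl)oxy]-1-[(triethylsilyl)oxy]cyclohex-4-en-1-yl]methyl benzoate
Product: 21 [(1R,2S,3S,6S)-2-acetoxy-6-methoxy-3-[(4-methoxybenzyl)oxy]-1-[(triethylsilyl)oxy]cyclohex-4-en-1-yl]methyl benzoate
Conditions: Ac2O, pyridine, DMAP (cat.), CH2Cl2, rt
Reagents that add atoms: acetic anhydride, CC(=O)OC(C)=O
Why: DMAP-catalysed acylation of the only free hydroxyl, the hindered secondary C2–OH.

Step 12
Reactants: 21 [(1R,2S,3S,6S)-2-acetoxy-6-methoxy-3-[(4-methoxybenzyl)oxy]-1-[(triethylsilyl)oxy]cyclohex-4-en-1-yl]methyl benzoate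
Product: 22 [(1R,2S,3S,6S)-2-acetoxy-3-hydroxy-6-methoxy-1-[(triethylsilyl)oxy]cyclohex-4-en-1-yl]methyl benzoate
Conditions: DDQ, CH2Cl2/pH 7 buffer, 0 °C
Reagents that add atoms: none
Why: Oxidative cleavage of the 4-methoxybenzyl ether through its benzylic oxocarbenium ion under buffered neutral conditions should spare the esters, the silyl ether and the allylic methyl ether and give the cis-hydroxy acetate without acetyl shift.

Step 13
Reactants: 22 [(1R,2S,3S,6S)-2-acetoxy-3-hydroxy-6-methoxy-1-[(triethylsilyl)oxy]cyclohex-4-en-1-yl]methyl benzoate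
Product: 23 [(1R,2S,3R,6S)-2-acetoxy-3-(benzoyloxy)-6-methoxy-1-[(triethylsilyl)oxy]cyclohex-4-en-1-yl]methyl benzoate
Conditions: PPh3, DIAD, PhCO2H, PhMe, 0 °C to rt
Reagents that add atoms: benzoic acid, OC(=O)c1ccccc1
Why: Mitsunobu esterification: benzoate displaces the C3 oxyphosphonium group by SN2 with inversion, turning the cis C2/C3 pair into the required trans pair, and the cis acetate cannot give anchimeric assistance.

Step 14
Reactants: 23 [(1R,2S,3R,6S)-2-acetoxy-3-(benzoyloxy)-6-methoxy-1-[(triethylsilyl)oxy]cyclohex-4-en-1-yl]methyl benzoate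
Product: 24 [(1R,2S,3R,6S)-2-acetoxy-3-(benzoyloxy)-1-hydroxy-6-methoxycyclohex-4-en-1-yl]methyl benzoate (CNP0130888.1)
Conditions: HF·pyridine, pyridine, THF, 0 °C to rt
Reagents that add atoms: none
Why: Fluoride cleavage of the tertiary triethylsilyl ether under buffered conditions that the three esters and the allylic ether should survive.

## Compound list

1 | methacrolein (2-methylprop-2-enal) | CC(=C)C=O | starting material
2 | 3,3-dimethoxy-2-methylprop-1-ene | C=C(C)C(OC)OC | intermediate
3 | 2-(dimethoxymethyl)prop-2-en-1-ol | C=C(CO)C(OC)OC | intermediate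
4 | (R)-[2-(dimethoxymethyl)oxiran-2-yl]methanol | OC[C@@]1(CO1)C(OC)OC | intermediate
5 | (R)-2-(dimethoxymethyl)-2,3-dihydroxypropyl benzoate | OC[C@@](O)(COC(=O)c1ccccc1)C(OC)OC | intermediate
6 | (S)-2-(dimethoxymethyl)-2,3-bis[(triethylsilyl)oxy]propyl benzoate | CC[Si](CC)(CC)OC[C@@](O[Si](CC)(CC)CC)(COC(=O)c1ccccc1)C(OC)OC | intermediate
7 | (S)-2-(dimethoxymethyl)-3-oxo-2-[(triethylsilyl)oxy]propyl benzoate | O=C[C@@](O[Si](CC)(CC)CC)(COC(=O)c1ccccc1)C(OC)OC | intermediate
8 | 4-methoxybenzyl alcohol | COc1ccc(CO)cc1 | starting material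
9 | trichloroethylene | ClC=C(Cl)Cl | starting material
10 | (E)-1-{[(1,2-dichloroethenyl)oxy]methyl}-4-methoxybenzene (not isolated) | COc1ccc(CO/C(Cl)=C\Cl)cc1 | intermediate
11 | lithium 2-[(4-methoxybenzyl)oxy]ethynide (not isolated) | [Li]C#COCc1ccc(OC)cc1 | intermediate
12 | 1-[(ethynyloxy)methyl]-4-methoxybenzene | COc1ccc(COC#C)cc1 | intermediate
13 | (E)-2-{2-[(4-methoxybenzyl)oxy]ethenyl}-4,4,5,5-tetramethyl-1,3,2-dioxaborolane | COc1ccc(CO/C=C/B2OC(C)(C)C(C)(C)O2)cc1 | intermediate
14 | (chloromethyl)trimethylsilane | C[Si](C)(C)CCl | starting material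
15 | lithium boronate complex of 13 carrying the chloro(trimethylsilyl)methyl group on boron (not isolated) | [Li+].COc1ccc(CO/C=C/[B-]2(C(Cl)[Si](C)(C)C)OC(C)(C)C(C)(C)O2)cc1 | intermediate
16 | rac-(E)-2-{3-[(4-methoxybenzyl)oxy]-1-(trimethylsilyl)prop-2-en-1-yl}-4,4,5,5-tetramethyl-1,3,2-dioxaborolane | COc1ccc(CO/C=C/C([Si](C)(C)C)B2OC(C)(C)C(C)(C)O2)cc1 | intermediate
17 | (2S,3S,4S,5Z)-2-(dimethoxymethyl)-4-[(4-methoxybenzyl)oxy]-3-[(4,4,5,5-tetramethyl-1,3,2-dioxaborolan-2-yl)oxy]-2-[(triethylsilyl)oxy]-6-(trimethylsilyl)hex-5-en-1-yl benzoate (not isolated) | C[Si](C)(C)/C=C\[C@H](OCc1ccc(OC)cc1)[C@H](OB2OC(C)(C)C(C)(C)O2)[C@@](O[Si](CC)(CC)CC)(COC(=O)c1ccccc1)C(OC)OC | intermediate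
18 | O-methyl oxocarbenium triflate formed from 17 by loss of one methoxy group at C6 (not isolated) | C[Si](C)(C)/C=C\[C@H](OCc1ccc(OC)cc1)[C@H](OB2OC(C)(C)C(C)(C)O2)[C@@](O[Si](CC)(CC)CC)(COC(=O)c1ccccc1)C=[O+]C.[O-]S(=O)(=O)C(F)(F)F | intermediate
19 | [(1S,2S,3S,6S)-6-methoxy-3-[(4-methoxybenzyl)oxy]-2-[(4,4,5,5-tetramethyl-1,3,2-dioxaborolan-2-yl)oxy]-1-[(triethylsilyl)oxy]cyclohex-4-en-1-yl]methyl benzoate (not isolated) | CO[C@H]1C=C[C@H](OCc2ccc(OC)cc2)[C@H](OB2OC(C)(C)C(C)(C)O2)[C@@]1(O[Si](CC)(CC)CC)COC(=O)c1ccccc1 | intermediate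
20 | [(1S,2S,3S,6S)-2-hydroxy-6-methoxy-3-[(4-methoxybenzyl)oxy]-1-[(triethylsilyl)oxy]cyclohex-4-en-1-yl]methyl benzoate | CO[C@H]1C=C[C@H](OCc2ccc(OC)cc2)[C@H](O)[C@@]1(O[Si](CC)(CC)CC)COC(=O)c1ccccc1 | intermediate
21 | [(1R,2S,3S,6S)-2-acetoxy-6-methoxy-3-[(4-methoxybenzyl)oxy]-1-[(triethylsilyl)oxy]cyclohex-4-en-1-yl]methyl benzoate | CO[C@H]1C=C[C@H](OCc2ccc(OC)cc2)[C@H](OC(C)=O)[C@@]1(O[Si](CC)(CC)CC)COC(=O)c1ccccc1 | intermediate
22 | [(1R,2S,3S,6S)-2-acetoxy-3-hydroxy-6-methoxy-1-[(triethylsilyl)oxy]cyclohex-4-en-1-yl]methyl benzoate | CO[C@H]1C=C[C@H](O)[C@H](OC(C)=O)[C@@]1(O[Si](CC)(CC)CC)COC(=O)c1ccccc1 | intermediate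
23 | [(1R,2S,3R,6S)-2-acetoxy-3-(benzoyloxy)-6-methoxy-1-[(triethylsilyl)oxy]cyclohex-4-en-1-yl]methyl benzoate | CO[C@H]1C=C[C@@H](OC(=O)c2ccccc2)[C@H](OC(C)=O)[C@@]1(O[Si](CC)(CC)CC)COC(=O)c1ccccc1 | intermediate
24 | [(1R,2S,3R,6S)-2-acetoxy-3-(benzoyloxy)-1-hydroxy-6-methoxycyclohex-4-en-1-yl]methyl benzoate (CNP0130888.1) | CO[C@H]1C=C[C@@H](OC(=O)c2ccccc2)[C@H](OC(C)=O)[C@@]1(O)COC(=O)c1ccccc1 | target

## Step count and risks

Total step count: 14. Longest linear sequence: 11 steps (steps 1 to 6, then 10 to 14); the reagent branch is steps 7 to 9.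

**Step 10.** A hindered neopentyl-type aldehyde meets a hindered, racemic allylboronate, so the addition may be slow, the mismatched pairing may erode facial selectivity at C2, and the pathway with an equatorial silyl group may leak to the trans vinylsilane, which cannot cyclise.

Fallback, from 7 to 20:
- 1-methoxy-4-({[3-(trimethylsilyl)prop-2-yn-1-yl]oxy}methyl)benzene F1 would be made from commercial 3-(trimethylsilyl)prop-2-yn-1-ol and 4-methoxybenzyl trichloroacetimidate (cat. TfOH).
- F1 is lithiated (s-BuLi, THF, −78 °C), transmetalated with ZnBr2 and added to 7. The allenylzinc should add anti-selectively under control of C1 to give (2S,3S,4S)-2-(dimethoxymethyl)-3-hydroxy-4-[(4-methoxybenzyl)oxy]-2-[(triethylsilyl)oxy]-6-(trimethylsilyl)hex-5-yn-1-yl benzoate F2.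
- Semihydrogenation (H2, Pd/CaCO3 poisoned with Pb(OAc)2, quinoline) should give the cis vinylsilane (2S,3S,4S,5Z)-2-(dimethoxymethyl)-3-hydroxy-4-[(4-methoxybenzyl)oxy]-2-[(triethylsilyl)oxy]-6-(trimethylsilyl)hex-5-en-1-yl benzoate F3 stereospecifically.
- F3 is closed with TMSOTf as in the second half of step 10, which returns to the route at 20.

**Step 9.** The hindered lithiated chlorosilane may complex poorly with the weakly Lewis acidic, donor-substituted alkenylboronate 13, so that it decomposes before the boronate complex forms, or the complex may rearrange incompletely.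

Fallback, from 12 and 14 back to 15 and 16, with the roles of the partners reversed:
- Hydrozirconation of 12 (Cp2Zr(H)Cl, 1 equiv) and iodinolysis (I2) should give (E)-1-{[(2-iodoethenyl)oxy]methyl}-4-methoxybenzene F4.
- Lithiation of 14 as in step 9, quench with B(OMe)3 and exchange with pinacol should give the stable α-chloro boronic ester 2-[chloro(trimethylsilyl)methyl]-4,4,5,5-tetramethyl-1,3,2-dioxaborolane F5.
- Iodine–lithium exchange on F4 (t-BuLi, −78 °C) and addition of the alkenyllithium to F5 should give the same boronate complex 15, which rearranges to 16.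

**Step 13.** The benzoate may attack C5 with allylic transposition, the oxyphosphonium ion may eliminate to a diene, or the acetyl group may shift from O2 to O3 before activation.

Fallback, from 22 to 24, replacing the substitution by oxidation and hydroxyl-directed reduction:
- Dess–Martin periodinane (NaHCO3, CH2Cl2) should give the enone [(1R,2R,6S)-2-acetoxy-6-methoxy-3-oxo-1-[(triethylsilyl)oxy]cyclohex-4-en-1-yl]methyl benzoate F6.
- HF·pyridine should free the tertiary alcohol to give [(1R,2R,6S)-2-acetoxy-1-hydroxy-6-methoxy-3-oxocyclohex-4-en-1-yl]methyl benzoate F7.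
- Evans–Saksena reduction (Me4NBH(OAc)3, MeCN/AcOH, −30 °C) should deliver hydride from the face of the C1 hydroxyl and give the 1,3-anti diol [(1R,2S,3R,6S)-2-acetoxy-1,3-dihydroxy-6-methoxycyclohex-4-en-1-yl]methyl benzoate F8.
- Selective benzoylation of the secondary allylic hydroxyl (BzCl, pyridine, 0 °C) rejoins the route at 24.

Further compounds

F1 | step 10 | 1-methoxy-4-({[3-(trimethylsilyl)prop-2-yn-1-yl]oxy}methyl)benzene | COc1ccc(COCC#C[Si](C)(C)C)cc1
F2 | step 10 | (2S,3S,4S)-2-(dimethoxymethyl)-3-hydroxy-4-[(4-methoxybenzyl)oxy]-2-[(triethylsilyl)oxy]-6-(trimethylsilyl)hex-5-yn-1-yl benzoate | C[Si](C)(C)C#C[C@H](OCc1ccc(OC)cc1)[C@H](O)[C@@](O[Si](CC)(CC)CC)(COC(=O)c1ccccc1)C(OC)OC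
F3 | step 10 | (2S,3S,4S,5Z)-2-(dimethoxymethyl)-3-hydroxy-4-[(4-methoxybenzyl)oxy]-2-[(triethylsilyl)oxy]-6-(trimethylsilyl)hex-5-en-1-yl benzoate | C[Si](C)(C)/C=C\[C@H](OCc1ccc(OC)cc1)[C@H](O)[C@@](O[Si](CC)(CC)CC)(COC(=O)c1ccccc1)C(OC)OC
F4 | step 9 | (E)-1-{[(2-iodoethenyl)oxy]methyl}-4-methoxybenzene | COc1ccc(CO/C=C/I)cc1
F5 | step 9 | 2-[chloro(trimethylsilyl)methyl]-4,4,5,5-tetramethyl-1,3,2-dioxaborolane | C[Si](C)(C)C(Cl)B1OC(C)(C)C(C)(C)O1
F6 | step 13 | [(1R,2R,6S)-2-acetoxy-6-methoxy-3-oxo-1-[(triethylsilyl)oxy]cyclohex-4-en-1-yl]methyl benzoate | CO[C@H]1C=CC(=O)[C@H](OC(C)=O)[C@@]1(O[Si](CC)(CC)CC)COC(=O)c1ccccc1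
F7 | step 13 | [(1R,2R,6S)-2-acetoxy-1-hydroxy-6-methoxy-3-oxocyclohex-4-en-1-yl]methyl benzoate | CO[C@H]1C=CC(=O)[C@H](OC(C)=O)[C@@]1(O)COC(=O)c1ccccc1
F8 | step 13 | [(1R,2S,3R,6S)-2-acetoxy-1,3-dihydroxy-6-methoxycyclohex-4-en-1-yl]methyl benzoate | CO[C@H]1C=C[C@@H](O)[C@H](OC(C)=O)[C@@]1(O)COC(=O)c1ccccc1
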